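**Plan**

1. Numbering: C1 is the pentyl methyl, C19 the vinyl terminus, and ring oxygen O1 links C6 and C9. The retrosynthesis cuts, in order, the stearate O–acyl bond, C10–C11, C3=C4 and C5–C6 (pentyl chain), then O1–C6, with C6 and C10 re-joined as the double bond of a cyclopentene.
2. Enabling feature: in the ring O1–C6–C7–C8–C9, O1 on C9 and the hydroxyl on C7 are syn across the C8 methylene. C7–C8–C9 with its neighbours C6 and C10 is therefore the carbon ring of cis-cyclopent-4-ene-1,3-diol, with C6 and C10 as its alkene carbons.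
3. Forward: the mono-TBDPS ether of the meso diol is ozonised and oxidised. The carbocycle opens between C6 and C10 and the free C9 hydroxyl closes the only ring of the route as a γ-lactone (O1–C6), leaving a carboxylic acid at C10.
4. The chain is then joined at C6 (lactol acetate allylation, cross-metathesis, hydrogenation to pentyl) and afterwards at C10 (aldehyde, nonenyl Grignard), followed by stearoylation and desilylation.
5. Stereochemistry: C7 and C9 come unchanged from the commercial enzymatic monoacetate. C6 is set cis to the C7 silyloxy group by inside attack on the ring oxocarbenium ion. C10 is set by α-chelation-controlled addition (threo).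

Key step: step 3

Remark: in step 7 the C7 silyl ether is assumed to follow the same inside-attack preference as an alkyl ether; the first fallback covers the case that it does not.

**Step 1**
Reactants: 1 (1S,4R)-cis-4-acetoxy-2-cyclopenten-1-ol
Product: 2 (1R,4S)-4-[(tert-butyldiphenylsilyl)oxy]cyclopent-2-en-1-yl acetate
Conditions: TBDPSCl, imidazole, DMF, 0 °C → rt
Reagents that add atoms: tert-butyl(chloro)diphenylsilane, CC(C)(C)[Si](Cl)(c1ccccc1)c1ccccc1
Why: Imidazole-promoted silyl ether formation on the only free hydroxyl fixes which of the two enantiotopic oxygens of the meso diol becomes the C7 oxygen, and no stereocentre is touched.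

**Step 2**
Reactants: 2 (1R,4S)-4-[(tert-butyldiphenylsilyl)oxy]cyclopent-2-en-1-yl acetate
Product: 3 (1R,4S)-4-[(tert-butyldiphenylsilyl)oxy]cyclopent-2-en-1-ol
Conditions: K2CO3 (0.2 equiv), MeOH, 0 °C → rt
Reagents that add atoms: none
Why: Base-catalysed transesterification removes the acetate while the TBDPS ether is inert, freeing the C9 hydroxyl that is to become O1.

**Step 3**
Reactants: 3 (1R,4S)-4-[(tert-butyldiphenylsilyl)oxy]cyclopent-2-en-1-ol
Product: 6 (2R,4S)-4-[(tert-butyldiphenylsilyl)oxy]-5-oxotetrahydrofuran-2-carboxylic acid, via hydroxy dialdehyde 4 (not isolated), via lactol aldehyde 5 (not isolated)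
Conditions: O3, CH2Cl2, −78 °C; Me2S, −78 °C → rt; concentrate; Jones reagent (CrO3, H2SO4, H2O), acetone, 0 °C
Reagents that add atoms: ozone, [O-][O+]=O; water, O
Why: Ozone adds to the only C=C by 1,3-dipolar cycloaddition and cycloreversion (Criegee ozonolysis), and Me2S reduces the peroxidic adducts to hydroxy dialdehyde 4, which cuts the carbocycle between C6 and C10. The C9 hydroxyl is γ to the C6 aldehyde and adds to it to close the five-membered lactol 5 (5-exo-trig addition to the carbonyl, forming O1–C6), whereas attack on the C10 aldehyde would need a three-membered ring and cannot compete. Jones oxidation then takes the lactol to the γ-lactone and the C10 aldehyde, through its hydrate, to the carboxylic acid; the closest known reaction type is the ozonolysis–oxidation of desymmetrised cis-cyclopent-4-ene-1,3-diol derivatives to 2,4-dioxygenated glutaric acid lactones. No stereocentre is created: C7 and C9 are carried over from 3, and the trans relation of the C7 silyloxy group and the C10 carboxyl across the lactone follows directly from the cis-diol. The only selectivity needed is which carbonyl the hydroxyl captures, and ring size decides it, so the two termini emerge differentiated as lactone (C6) and acid (C10). The TBDPS ether should tolerate ozone and brief exposure to Jones reagent at 0 °C, and the acidic medium should avoid epimerisation α to the aldehydes.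

**Step 4**
Reactants: 6 (2R,4S)-4-[(tert-butyldiphenylsilyl)oxy]-5-oxotetrahydrofuran-2-carboxylic acid
Product: 7 (3S,5R)-3-[(tert-butyldiphenylsilyl)oxy]-5-(hydroxymethyl)dihydrofuran-2(3H)-one
Conditions: BH3·SMe2, THF, 0 °C → rt; MeOH quench
Reagents that add atoms: none
Why: Chemoselective borane reduction of a carboxylic acid (through the acyloxyborane) in the presence of a γ-lactone and a silyl ether should give the C10 primary alcohol without base and hence without epimerisation at C7 or C9.

**Step 5**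
Reactants: 7 (3S,5R)-3-[(tert-butyldiphenylsilyl)oxy]-5-(hydroxymethyl)dihydrofuran-2(3H)-one
Product: 8 (3S,5R)-5-[(benzyloxy)methyl]-3-[(tert-butyldiphenylsilyl)oxy]dihydrofuran-2(3H)-one
Conditions: benzyl 2,2,2-trichloroacetimidate, TfOH (cat.), CH2Cl2/cyclohexane, 0 °C → rt
Reagents that add atoms: benzyl 2,2,2-trichloroacetimidate, N=C(OCc1ccccc1)C(Cl)(Cl)Cl
Why: Acid-catalysed O-benzylation with a trichloroacetimidate avoids alkoxide formation, so the base-sensitive α-silyloxy lactone should be neither opened nor epimerised.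

**Step 6**
Reactants: 8 (3S,5R)-5-[(benzyloxy)methyl]-3-[(tert-butyldiphenylsilyl)oxy]dihydrofuran-2(3H)-one
Product: 10 (3S,5R)-5-[(benzyloxy)methyl]-3-[(tert-butyldiphenylsilyl)oxy]tetrahydrofuran-2-yl acetate (anomeric mixture), via aluminium hemiacetal 9 (not isolated)
Conditions: DIBAL-H, CH2Cl2, −78 °C; then pyridine, DMAP, Ac2O, −78 → 0 °C
Reagents that add atoms: acetic anhydride, CC(=O)OC(C)=O
Why: One-pot reductive acetylation: DIBAL-H stops at the tetrahedral aluminium hemiacetal at −78 °C, which is acetylated in situ to the anomeric acetate, whose configuration is of no consequence.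

**Step 7**
Reactants: 10 (3S,5R)-5-[(benzyloxy)methyl]-3-[(tert-butyldiphenylsilyl)oxy]tetrahydrofuran-2-yl acetate; 11 allyltrimethylsilane
Product: 12 tert-butyl{[(2S,3S,5R)-5-[(benzyloxy)methyl]-2-(prop-2-en-1-yl)tetrahydrofuran-3-yl]oxy}diphenylsilane
Conditions: 11, BF3·OEt2, CH2Cl2, −78 °C
Reagents that add atoms: allyltrimethylsilane (11), C=CC[Si](C)(C)C
Why: BF3 ionises the anomeric acetate to the five-membered oxocarbenium ion and the allylsilane adds in a Hosomi–Sakurai C-glycosylation; by the inside-attack model the C7 oxygen substituent sits pseudo-equatorial and the nucleophile enters on the inside face of that envelope, which should set C6 (S) cis to the C7 silyloxy group and trans to the C9 substituent.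

**Step 8**
Reactants: 12 tert-butyl{[(2S,3S,5R)-5-[(benzyloxy)methyl]-2-(prop-2-en-1-yl)tetrahydrofuran-3-yl]oxy}diphenylsilane; 13 (E)-hex-3-ene
Product: 14 tert-butyl{[(2S,3S,5R)-5-[(benzyloxy)methyl]-2-(pent-2-en-1-yl)tetrahydrofuran-3-yl]oxy}diphenylsilane (E/Z mixture)
Conditions: 13 (excess), Grubbs second-generation catalyst (5 mol%), CH2Cl2, 40 °C
Reagents that add atoms: (E)-hex-3-ene (13), CC/C=C/CC
Why: Olefin cross-metathesis of a terminal alkene with an excess of a symmetrical internal alkene should give the pent-2-enyl chain with loss of volatile but-1-ene, and the alkene geometry is irrelevant because the next step saturates it.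

**Step 9**
Reactants: 14 tert-butyl{[(2S,3S,5R)-5-[(benzyloxy)methyl]-2-(pent-2-en-1-yl)tetrahydrofuran-3-yl]oxy}diphenylsilane
Product: 15 [(2R,4S,5S)-4-[(tert-butyldiphenylsilyl)oxy]-5-pentyltetrahydrofuran-2-yl]methanol
Conditions: H2 (1 atm), Pd(OH)2/C, EtOAc/EtOH, rt
Reagents that add atoms: none
Why: Heterogeneous catalytic hydrogenation saturates the alkene and hydrogenolyses the benzyl ether in the same operation, while the silyl ether and the ring stereocentres are unaffected.

**Step 10**
Reactants: 15 [(2R,4S,5S)-4-[(tert-butyldiphenylsilyl)oxy]-5-pentyltetrahydrofuran-2-yl]methanol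
Product: 16 (2R,4S,5S)-4-[(tert-butyldiphenylsilyl)oxy]-5-pentyltetrahydrofuran-2-carbaldehyde
Conditions: Dess–Martin periodinane, CH2Cl2, 0 °C → rt; used crude
Reagents that add atoms: none
Why: Dess–Martin oxidation converts the primary alcohol to the α-alkoxy aldehyde under mild, non-basic conditions that should not epimerise C9.

**Step 11**
Reactants: 16 (2R,4S,5S)-4-[(tert-butyldiphenylsilyl)oxy]-5-pentyltetrahydrofuran-2-carbaldehyde; 17 9-bromonon-1-ene
Product: 19 (1R)-1-[(2R,4S,5S)-4-[(tert-butyldiphenylsilyl)oxy]-5-pentyltetrahydrofuran-2-yl]dec-9-en-1-ol, via non-8-en-1-ylmagnesium bromide 18 (not isolated)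
Conditions: 17, Mg, Et2O, rt; 16, MgBr2·OEt2, CH2Cl2, −78 °C, then the Grignard solution, −78 → −40 °C; aq. NH4Cl
Reagents that add atoms: 9-bromonon-1-ene (17), C=CCCCCCCCBr
Why: Grignard addition under α-chelation control: Mg(II) bridges the aldehyde oxygen and O1 in a five-membered chelate and the alkyl group adds to the carbonyl face opposite C8, which should give the threo (10R) alcohol, the bulky C7 silyl ether being too poor a ligand to offer a competing chelate.

**Step 12**
Reactants: 19 (1R)-1-[(2R,4S,5S)-4-[(tert-butyldiphenylsilyl)oxy]-5-pentyltetrahydrofuran-2-yl]dec-9-en-1-ol; 20 stearic acid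
Product: 21 (1R)-1-[(2R,4S,5S)-4-[(tert-butyldiphenylsilyl)oxy]-5-pentyltetrahydrofuran-2-yl]dec-9-en-1-yl octadecanoate
Conditions: 20, DCC, DMAP (cat.), CH2Cl2, 0 °C → rt
Reagents that add atoms: stearic acid (20), CCCCCCCCCCCCCCCCCC(=O)O
Why: Steglich esterification acylates the only free hydroxyl through the O-acylisourea and acylpyridinium, with retention at C10.

**Step 13**
Reactants: 21 (1R)-1-[(2R,4S,5S)-4-[(tert-butyldiphenylsilyl)oxy]-5-pentyltetrahydrofuran-2-yl]dec-9-en-1-yl octadecanoate
Product: 22 (1R)-1-[(2R,4S,5S)-4-hydroxy-5-pentyltetrahydrofuran-2-yl]dec-9-en-1-yl octadecanoate (CNP0342202.1)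
Conditions: TBAF, AcOH, THF, rt → 40 °C
Reagents that add atoms: none
Why: Fluoride-mediated desilylation buffered with acetic acid should spare the stearate, and acyl migration to O7 is disfavoured because O7 and the C10 ester lie on opposite faces of the ring.

**Compound list**

1 | (1S,4R)-cis-4-acetoxy-2-cyclopenten-1-ol | CC(=O)O[C@@H]1C[C@H](O)C=C1 | starting material
2 | (1R,4S)-4-[(tert-butyldiphenylsilyl)oxy]cyclopent-2-en-1-yl acetate | CC(=O)O[C@@H]1C[C@H](O[Si](c2ccccc2)(c2ccccc2)C(C)(C)C)C=C1 | intermediate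
3 | (1R,4S)-4-[(tert-butyldiphenylsilyl)oxy]cyclopent-2-en-1-ol | O[C@@H]1C[C@H](O[Si](c2ccccc2)(c2ccccc2)C(C)(C)C)C=C1 | intermediate
4 | (2S,4R)-2-[(tert-butyldiphenylsilyl)oxy]-4-hydroxypentanedial | O=C[C@H](O)C[C@H](O[Si](c1ccccc1)(c1ccccc1)C(C)(C)C)C=O | intermediate (not isolated)
5 | (2R,4S)-4-[(tert-butyldiphenylsilyl)oxy]-5-hydroxytetrahydrofuran-2-carbaldehyde (anomeric mixture) | O=C[C@H]1C[C@H](O[Si](c2ccccc2)(c2ccccc2)C(C)(C)C)C(O)O1 | intermediate (not isolated)
6 | (2R,4S)-4-[(tert-butyldiphenylsilyl)oxy]-5-oxotetrahydrofuran-2-carboxylic acid | OC(=O)[C@H]1C[C@H](O[Si](c2ccccc2)(c2ccccc2)C(C)(C)C)C(=O)O1 | intermediate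
7 | (3S,5R)-3-[(tert-butyldiphenylsilyl)oxy]-5-(hydroxymethyl)dihydrofuran-2(3H)-one | OC[C@H]1C[C@H](O[Si](c2ccccc2)(c2ccccc2)C(C)(C)C)C(=O)O1 | intermediate
8 | (3S,5R)-5-[(benzyloxy)methyl]-3-[(tert-butyldiphenylsilyl)oxy]dihydrofuran-2(3H)-one | c1ccccc1COC[C@H]1C[C@H](O[Si](c2ccccc2)(c2ccccc2)C(C)(C)C)C(=O)O1 | intermediate
9 | {[(3S,5R)-5-[(benzyloxy)methyl]-3-[(tert-butyldiphenylsilyl)oxy]tetrahydrofuran-2-yl]oxy}bis(2-methylpropyl)aluminium (aluminium hemiacetal) | c1ccccc1COC[C@H]1C[C@H](O[Si](c2ccccc2)(c2ccccc2)C(C)(C)C)C(O[Al](CC(C)C)CC(C)C)O1 | intermediate (not isolated)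
10 | (3S,5R)-5-[(benzyloxy)methyl]-3-[(tert-butyldiphenylsilyl)oxy]tetrahydrofuran-2-yl acetate (anomeric mixture) | c1ccccc1COC[C@H]1C[C@H](O[Si](c2ccccc2)(c2ccccc2)C(C)(C)C)C(OC(C)=O)O1 | intermediate
11 | allyltrimethylsilane | C=CC[Si](C)(C)C | starting material
12 | tert-butyl{[(2S,3S,5R)-5-[(benzyloxy)methyl]-2-(prop-2-en-1-yl)tetrahydrofuran-3-yl]oxy}diphenylsilane | c1ccccc1COC[C@H]1C[C@H](O[Si](c2ccccc2)(c2ccccc2)C(C)(C)C)[C@H](CC=C)O1 | intermediate
13 | (E)-hex-3-ene | CC/C=C/CC | starting material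
14 | tert-butyl{[(2S,3S,5R)-5-[(benzyloxy)methyl]-2-(pent-2-en-1-yl)tetrahydrofuran-3-yl]oxy}diphenylsilane (E/Z mixture) | c1ccccc1COC[C@H]1C[C@H](O[Si](c2ccccc2)(c2ccccc2)C(C)(C)C)[C@H](CC=CCC)O1 | intermediate
15 | [(2R,4S,5S)-4-[(tert-butyldiphenylsilyl)oxy]-5-pentyltetrahydrofuran-2-yl]methanol | OC[C@H]1C[C@H](O[Si](c2ccccc2)(c2ccccc2)C(C)(C)C)[C@H](CCCCC)O1 | intermediate
16 | (2R,4S,5S)-4-[(tert-butyldiphenylsilyl)oxy]-5-pentyltetrahydrofuran-2-carbaldehyde | O=C[C@H]1C[C@H](O[Si](c2ccccc2)(c2ccccc2)C(C)(C)C)[C@H](CCCCC)O1 | intermediate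
17 | 9-bromonon-1-ene | C=CCCCCCCCBr | starting material
18 | non-8-en-1-ylmagnesium bromide | C=CCCCCCCC[Mg]Br | intermediate (not isolated)
19 | (1R)-1-[(2R,4S,5S)-4-[(tert-butyldiphenylsilyl)oxy]-5-pentyltetrahydrofuran-2-yl]dec-9-en-1-ol | C=CCCCCCCC[C@@H](O)[C@H]1C[C@H](O[Si](c2ccccc2)(c2ccccc2)C(C)(C)C)[C@H](CCCCC)O1 | intermediate
20 | stearic acid (octadecanoic acid) | CCCCCCCCCCCCCCCCCC(=O)O | starting material
21 | (1R)-1-[(2R,4S,5S)-4-[(tert-butyldiphenylsilyl)oxy]-5-pentyltetrahydrofuran-2-yl]dec-9-en-1-yl octadecanoate | C=CCCCCCCC[C@@H](OC(=O)CCCCCCCCCCCCCCCCC)[C@H]1C[C@H](O[Si](c2ccccc2)(c2ccccc2)C(C)(C)C)[C@H](CCCCC)O1 | intermediate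
22 | (1R)-1-[(2R,4S,5S)-4-hydroxy-5-pentyltetrahydrofuran-2-yl]dec-9-en-1-yl octadecanoate | C=CCCCCCCC[C@@H](OC(=O)CCCCCCCCCCCCCCCCC)[C@H]1C[C@H](O)[C@H](CCCCC)O1 | target

**Step count**

Total: 13 steps. Longest linear sequence: 13 steps (1 → 22); 11, 13, 17 and 20 are commercial and enter directly.

**Steps most likely to fail**

Step 7. The addition to the oxocarbenium ion may show poor facial selectivity if the bulky silyl ether shields the inside face or shifts the envelope equilibrium, so that the allyl group enters trans to the C7 oxygen. The fallback sets C6 by a substrate-controlled ring closure instead; it sets out from 8 and returns at 15. Lactone 8 would be reduced with DIBAL-H (CH2Cl2, −78 °C) and the lactol (3S,5R)-5-[(benzyloxy)methyl]-3-[(tert-butyldiphenylsilyl)oxy]tetrahydrofuran-2-ol F1 isolated. Wittig methylenation (Ph3P=CH2, THF) would open it to (2R,4S)-1-(benzyloxy)-4-[(tert-butyldiphenylsilyl)oxy]hex-5-en-2-ol F2. Kinetic iodoetherification (I2, NaHCO3, MeCN, 0 °C) would then re-form O1–C6 by 5-exo attack of the C9 hydroxyl; the allylic oxygen is known to direct the iodomethyl group cis to itself in 4-pentene-1,3-diol derivatives, which should give tert-butyl{[(2R,3S,5R)-5-[(benzyloxy)methyl]-2-(iodomethyl)tetrahydrofuran-3-yl]oxy}diphenylsilane F3. Lithium dibutylcuprate (Et2O, −40 → 0 °C) would displace the primary iodide to give tert-butyl{[(2S,3S,5R)-5-[(benzyloxy)methyl]-2-pentyltetrahydrofuran-3-yl]oxy}diphenylsilane F4, and hydrogenolysis (H2, Pd(OH)2/C) would deliver 15.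

Step 11. Chelation control may erode through competition from the non-chelated (Felkin–Anh) pathway, giving the C10 epimer. The fallback fixes C10 by SN2 inversion instead of facial selectivity; it sets out from 16 and returns at 21. Aldehyde 16 would be treated with 18 in THF without a chelating additive, and the epimeric alcohol (1S)-1-[(2R,4S,5S)-4-[(tert-butyldiphenylsilyl)oxy]-5-pentyltetrahydrofuran-2-yl]dec-9-en-1-ol F5 separated. Mitsunobu esterification with 20 (PPh3, DIAD, toluene, 0 °C → rt) would install the stearate with inversion at C10 and give 21. Any 19 formed alongside would go through step 12, so both epimers converge.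

Step 3. The open-chain hydroxy dialdehyde may be oxidised at its free C9 hydroxyl or degrade as an α-hydroxy aldehyde before the lactol closes, and epimerisation α to the aldehydes may occur during the solvent change. The fallback cleaves the ring with the C9 oxygen still masked and lactonises afterwards; it sets out from 2 and returns at 6. Ozonolysis of 2 (O3, CH2Cl2, −78 °C; Me2S) would give (2R,4S)-4-[(tert-butyldiphenylsilyl)oxy]-1,5-dioxopentan-2-yl acetate F6. Pinnick oxidation (NaClO2, NaH2PO4, 2-methyl-2-butene, t-BuOH/H2O) would take it to (2R,4S)-2-(acetyloxy)-4-[(tert-butyldiphenylsilyl)oxy]pentanedioic acid F7. Methanolysis of the acetate (K2CO3, MeOH) and acidification would give (2S,4R)-2-[(tert-butyldiphenylsilyl)oxy]-4-hydroxypentanedioic acid F8. This should lactonise (cat. TsOH, toluene) through the only hydroxyl–carboxyl pair able to form a five-membered ring, giving 6.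

**Further compounds**

F1 | step 7 | (3S,5R)-5-[(benzyloxy)methyl]-3-[(tert-butyldiphenylsilyl)oxy]tetrahydrofuran-2-ol (anomeric mixture) | c1ccccc1COC[C@H]1C[C@H](O[Si](c2ccccc2)(c2ccccc2)C(C)(C)C)C(O)O1
F2 | step 7 | (2R,4S)-1-(benzyloxy)-4-[(tert-butyldiphenylsilyl)oxy]hex-5-en-2-ol | c1ccccc1COC[C@H](O)C[C@H](O[Si](c2ccccc2)(c2ccccc2)C(C)(C)C)C=C
F3 | step 7 | tert-butyl{[(2R,3S,5R)-5-[(benzyloxy)methyl]-2-(iodomethyl)tetrahydrofuran-3-yl]oxy}diphenylsilane | c1ccccc1COC[C@H]1C[C@H](O[Si](c2ccccc2)(c2ccccc2)C(C)(C)C)[C@H](CI)O1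
F4 | step 7 | tert-butyl{[(2S,3S,5R)-5-[(benzyloxy)methyl]-2-pentyltetrahydrofuran-3-yl]oxy}diphenylsilane | c1ccccc1COC[C@H]1C[C@H](O[Si](c2ccccc2)(c2ccccc2)C(C)(C)C)[C@H](CCCCC)O1
F5 | step 11 | (1S)-1-[(2R,4S,5S)-4-[(tert-butyldiphenylsilyl)oxy]-5-pentyltetrahydrofuran-2-yl]dec-9-en-1-ol | C=CCCCCCCC[C@H](O)[C@H]1C[C@H](O[Si](c2ccccc2)(c2ccccc2)C(C)(C)C)[C@H](CCCCC)O1
F6 | step 3 | (2R,4S)-4-[(tert-butyldiphenylsilyl)oxy]-1,5-dioxopentan-2-yl acetate | O=C[C@H](OC(C)=O)C[C@H](O[Si](c1ccccc1)(c1ccccc1)C(C)(C)C)C=O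
F7 | step 3 | (2R,4S)-2-(acetyloxy)-4-[(tert-butyldiphenylsilyl)oxy]pentanedioic acid | OC(=O)[C@H](OC(C)=O)C[C@H](O[Si](c1ccccc1)(c1ccccc1)C(C)(C)C)C(=O)O
F8 | step 3 | (2S,4R)-2-[(tert-butyldiphenylsilyl)oxy]-4-hydroxypentanedioic acid | OC(=O)[C@H](O)C[C@H](O[Si](c1ccccc1)(c1ccccc1)C(C)(C)C)C(=O)O
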